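**Retrosynthetic overview**
1. Target 17 ⇐ triol 16 ⇐ alcohol 15: the dihydropyran ring, the only ring made, is closed last by intramolecular Mitsunobu O1–C2 etherification after debenzylation.
2. 15 ⇐ 12 ⇐ 11: the C2 hydroxymethyl comes from ozonolysis/NaBH4 of an (E)-propenyl group; the 2'-OMe comes from methylation of the Claisen phenol.
3. 11 ⇐ 9 (key step): aromatic Claisen [3,3] rearrangement of an (S,E)-aryl allyl ether forms the C3–C1' bond and sets C3 by 1,3-chirality transfer.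
4. 9 ⇐ 7 + 4: the E-alkene comes from alkyne hydroboration/Suzuki coupling with the A-ring benzyl bromide; 7 ⇐ 2,3,4-trimethoxyphenol + (R)-but-3-yn-2-ol (Mitsunobu, inversion).
5. 4 ⇐ 2,4-dihydroxy-3-methoxybenzaldehyde (benzylation, reduction, bromination); both benzene rings are bought.

Assumption: 2,4-dihydroxy-3-methoxybenzaldehyde, 2,3,4-trimethoxyphenol and (R)-but-3-yn-2-ol (≥98% ee) are taken as catalogue chemicals.

The target is (3S)-7-hydroxy-8,2',3',4',5'-pentamethoxyisoflavan. The route has not been run; conditions are proposed from standard practice.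

**Step 1**
Reactants: 1 2,4-dihydroxy-3-methoxybenzaldehyde
Product: 2 2,4-bis(benzyloxy)-3-methoxybenzaldehyde
Conditions: BnBr (2.4 equiv), K2CO3, DMF, 60 °C
Reagents that add atoms: benzyl bromide, BrCc1ccccc1
Why: Double Williamson ether synthesis; the free 4-OH alkylates first and the chelated 2-OH follows on warming.

**Step 2**
Reactants: 2 2,4-bis(benzyloxy)-3-methoxybenzaldehyde
Product: 3 [2,4-bis(benzyloxy)-3-methoxyphenyl]methanol
Conditions: NaBH4, MeOH/THF, 0 °C
Reagents that add atoms: none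
Why: Borohydride reduction of an aryl aldehyde; benzyl and methyl ethers are inert.

**Step 3**
Reactants: 3 [2,4-bis(benzyloxy)-3-methoxyphenyl]methanol
Product: 4 1,3-bis(benzyloxy)-4-(bromomethyl)-2-methoxybenzene
Conditions: PBr3 (0.4 equiv), Et2O, 0 °C; used crude at once
Reagents that add atoms: phosphorus tribromide, BrP(Br)Br
Why: PBr3 bromination of an activated benzylic alcohol is fast at 0 °C; the electron-rich bromide is labile and is not stored.

**Step 4**
Reactants: 5 2,3,4-trimethoxyphenol; 6 (R)-but-3-yn-2-ol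
Product: 7 1-{[(2S)-but-3-yn-2-yl]oxy}-2,3,4-trimethoxybenzene
Conditions: PPh3, DIAD, THF, 0 °C → rt
Reagents that add atoms: none
Why: Mitsunobu etherification is a clean SN2 at the propargylic carbinol, so the bought (R) centre is inverted to the (S) aryl ether, the only source of chirality in the route.

**Step 5**
Reactants: 7 1-{[(2S)-but-3-yn-2-yl]oxy}-2,3,4-trimethoxybenzene; 4 1,3-bis(benzyloxy)-4-(bromomethyl)-2-methoxybenzene
Product: 9 1,3-bis(benzyloxy)-2-methoxy-4-[(2E,4S)-4-(2,3,4-trimethoxyphenoxy)pent-2-en-1-yl]benzene, via E-alkenyl pinacol boronate 8 (not isolated)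
Conditions: HBpin, Cp2Zr(H)Cl (10 mol%), Et3N (10 mol%), neat, 60 °C; then 4, Pd(dppf)Cl2 (5 mol%), K2CO3, THF/H2O, 50 °C
Reagents that add atoms: none
Why: Zr-catalysed syn-hydroboration of the terminal alkyne gives only the E-alkenylboronate, and Suzuki–Miyaura sp2–sp3 coupling with the benzylic bromide keeps the geometry and does not touch the C–O stereocentre.

**Step 6**
Reactants: 9 1,3-bis(benzyloxy)-2-methoxy-4-[(2E,4S)-4-(2,3,4-trimethoxyphenoxy)pent-2-en-1-yl]benzene
Product: 11 6-{(2R,3E)-1-[2,4-bis(benzyloxy)-3-methoxyphenyl]pent-3-en-2-yl}-2,3,4-trimethoxyphenol, via ortho-dienone 10 (not isolated)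
Conditions: Eu(fod)3 (10 mol%), CHCl3, 60 °C
Reagents that add atoms: none
Why: Aromatic Claisen [3,3]-sigmatropic rearrangement through a chair transition state with methyl equatorial; C–O cleavage and C–C formation occur on the same face of the allyl unit, so the (S) ether centre is relayed into the (R) benzylic centre (future C3) with an E-propenyl group at the only free ortho position, and dienone 10 tautomerises to the phenol.

**Step 7**
Reactants: 11 6-{(2R,3E)-1-[2,4-bis(benzyloxy)-3-methoxyphenyl]pent-3-en-2-yl}-2,3,4-trimethoxyphenol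
Product: 12 1-{(2R,3E)-1-[2,4-bis(benzyloxy)-3-methoxyphenyl]pent-3-en-2-yl}-2,3,4,5-tetramethoxybenzene
Conditions: MeI, K2CO3, DMF, rt
Reagents that add atoms: iodomethane, CI
Why: Williamson O-methylation of the only free phenol completes the tetramethoxy B ring; the benzylic/allylic C–H is not acidic enough to epimerise with carbonate.

**Step 8**
Reactants: 12 1-{(2R,3E)-1-[2,4-bis(benzyloxy)-3-methoxyphenyl]pent-3-en-2-yl}-2,3,4,5-tetramethoxybenzene
Product: 15 (2S)-3-[2,4-bis(benzyloxy)-3-methoxyphenyl]-2-(2,3,4,5-tetramethoxyphenyl)propan-1-ol, via secondary ozonide 13 (not isolated), via aldehyde 14 (not isolated)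
Conditions: O3, CH2Cl2, −78 °C (Sudan Red 7B end point); then NaBH4, MeOH, −78 → 0 °C
Reagents that add atoms: ozone, [O-][O+]=O
Why: Ozonolysis with reductive work-up cleaves the propenyl group to CH2OH; the α-aryl aldehyde is reduced cold before it can enolise, and the descriptor changes from R to S only because CH2OH now outranks the aryl group.

**Step 9**
Reactants: 15 (2S)-3-[2,4-bis(benzyloxy)-3-methoxyphenyl]-2-(2,3,4,5-tetramethoxyphenyl)propan-1-ol
Product: 16 4-[(2S)-3-hydroxy-2-(2,3,4,5-tetramethoxyphenyl)propyl]-2-methoxybenzene-1,3-diol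
Conditions: H2 (1 atm), 10% Pd/C, EtOAc/EtOH, rt
Reagents that add atoms: none
Why: Hydrogenolysis removes both O-benzyl groups; methyl ethers, the primary alcohol and the C–C stereocentre are untouched.

**Step 10**
Reactants: 16 4-[(2S)-3-hydroxy-2-(2,3,4,5-tetramethoxyphenyl)propyl]-2-methoxybenzene-1,3-diol
Product: 17 (3S)-8-methoxy-3-(2,3,4,5-tetramethoxyphenyl)-3,4-dihydro-2H-1-benzopyran-7-ol
Conditions: PPh3, DIAD, THF (0.01 M), 0 °C → rt
Reagents that add atoms: none
Why: Intramolecular Mitsunobu etherification; only the ortho phenol can reach the activated primary carbon (6-exo-tet), the 7-OH can react only intermolecularly and is suppressed by dilution, and the stereocentre is not involved.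

**Compound list**
1 | 2,4-dihydroxy-3-methoxybenzaldehyde | O=Cc1ccc(O)c(OC)c1O | starting material
2 | 2,4-bis(benzyloxy)-3-methoxybenzaldehyde | O=Cc1ccc(OCc2ccccc2)c(OC)c1OCc1ccccc1 | intermediate
3 | [2,4-bis(benzyloxy)-3-methoxyphenyl]methanol | OCc1ccc(OCc2ccccc2)c(OC)c1OCc1ccccc1 | intermediate
4 | 1,3-bis(benzyloxy)-4-(bromomethyl)-2-methoxybenzene | BrCc1ccc(OCc2ccccc2)c(OC)c1OCc1ccccc1 | intermediate
5 | 2,3,4-trimethoxyphenol | COc1ccc(O)c(OC)c1OC | starting material
6 | (R)-but-3-yn-2-ol | C[C@@H](O)C#C | starting material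
7 | 1-{[(2S)-but-3-yn-2-yl]oxy}-2,3,4-trimethoxybenzene | C[C@H](Oc1ccc(OC)c(OC)c1OC)C#C | intermediate
8 | 2-[(1E,3S)-3-(2,3,4-trimethoxyphenoxy)but-1-en-1-yl]-4,4,5,5-tetramethyl-1,3,2-dioxaborolane | C[C@H](Oc1ccc(OC)c(OC)c1OC)/C=C/B1OC(C)(C)C(C)(C)O1 | intermediate (not isolated)
9 | 1,3-bis(benzyloxy)-2-methoxy-4-[(2E,4S)-4-(2,3,4-trimethoxyphenoxy)pent-2-en-1-yl]benzene | C[C@H](Oc1ccc(OC)c(OC)c1OC)/C=C/Cc1ccc(OCc2ccccc2)c(OC)c1OCc1ccccc1 | intermediate
10 | (6R)-6-{(2R,3E)-1-[2,4-bis(benzyloxy)-3-methoxyphenyl]pent-3-en-2-yl}-2,3,4-trimethoxycyclohexa-2,4-dien-1-one | O=C1C(OC)=C(OC)C(OC)=C[C@H]1[C@H](Cc1ccc(OCc2ccccc2)c(OC)c1OCc1ccccc1)/C=C/C | intermediate (not isolated)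
11 | 6-{(2R,3E)-1-[2,4-bis(benzyloxy)-3-methoxyphenyl]pent-3-en-2-yl}-2,3,4-trimethoxyphenol | C/C=C/[C@@H](Cc1ccc(OCc2ccccc2)c(OC)c1OCc1ccccc1)c1cc(OC)c(OC)c(OC)c1O | intermediate
12 | 1-{(2R,3E)-1-[2,4-bis(benzyloxy)-3-methoxyphenyl]pent-3-en-2-yl}-2,3,4,5-tetramethoxybenzene | C/C=C/[C@@H](Cc1ccc(OCc2ccccc2)c(OC)c1OCc1ccccc1)c1cc(OC)c(OC)c(OC)c1OC | intermediate
13 | 3-{(1S)-2-[2,4-bis(benzyloxy)-3-methoxyphenyl]-1-(2,3,4,5-tetramethoxyphenyl)ethyl}-5-methyl-1,2,4-trioxolane (ring diastereomers) | CC1OC(OO1)[C@@H](Cc1ccc(OCc2ccccc2)c(OC)c1OCc1ccccc1)c1cc(OC)c(OC)c(OC)c1OC | intermediate (not isolated)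
14 | (2S)-3-[2,4-bis(benzyloxy)-3-methoxyphenyl]-2-(2,3,4,5-tetramethoxyphenyl)propanal | O=C[C@@H](Cc1ccc(OCc2ccccc2)c(OC)c1OCc1ccccc1)c1cc(OC)c(OC)c(OC)c1OC | intermediate (not isolated)
15 | (2S)-3-[2,4-bis(benzyloxy)-3-methoxyphenyl]-2-(2,3,4,5-tetramethoxyphenyl)propan-1-ol | OC[C@@H](Cc1ccc(OCc2ccccc2)c(OC)c1OCc1ccccc1)c1cc(OC)c(OC)c(OC)c1OC | intermediate
16 | 4-[(2S)-3-hydroxy-2-(2,3,4,5-tetramethoxyphenyl)propyl]-2-methoxybenzene-1,3-diol | OC[C@@H](Cc1ccc(O)c(OC)c1O)c1cc(OC)c(OC)c(OC)c1OC | intermediate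
17 | (3S)-8-methoxy-3-(2,3,4,5-tetramethoxyphenyl)-3,4-dihydro-2H-1-benzopyran-7-ol | COc1cc([C@H]2COc3c(ccc(O)c3OC)C2)c(OC)c(OC)c1OC | target

**Totals**
Total step count: 10. Longest linear sequence: 9 steps (1 → 2 → 3 → 4 → 9 → 11 → 12 → 15 → 16 → 17).

**Three steps most likely to fail**

Step 5 (one-pot hydroboration/Suzuki coupling). The electron-rich benzyl bromide 4 may hydrolyse or homocouple, and Pd(0) could ionise the allylic aryl ether 9 and erode its ee. The fallback sets out from bromide 4 and alcohol 6 and comes back at 9. Alcohol 6 is deprotonated twice with EtMgBr in THF and coupled with 4 under CuBr·SMe2 catalysis to give (2R)-5-[2,4-bis(benzyloxy)-3-methoxyphenyl]pent-3-yn-2-ol F1. Alkoxide-directed trans-hydroalumination with Red-Al (THF, 0 °C) gives (2R,3E)-5-[2,4-bis(benzyloxy)-3-methoxyphenyl]pent-3-en-2-ol F2. Mitsunobu etherification of F2 with phenol 5 (PPh3, DIAD, toluene, 0 °C) then proceeds with inversion to the (S,E)-ether 9. This builds the E-olefin without palladium.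

Step 8 (ozonolysis/NaBH4). Ozone may attack the two electron-rich arenes or the benzyl ethers, and aldehyde 14 can epimerise if it survives too long. The fallback sets out from 12 and comes back at 15. Upjohn dihydroxylation (K2OsO4·2H2O cat., NMO, acetone/H2O) gives (4S)-5-[2,4-bis(benzyloxy)-3-methoxyphenyl]-4-(2,3,4,5-tetramethoxyphenyl)pentane-2,3-diol F3 as a diastereomer mixture at C2/C3. Glycol cleavage with NaIO4 on silica (CH2Cl2, 0 °C), followed at once by NaBH4/MeOH on the filtrate, gives 15.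

Step 10 (Mitsunobu cyclisation with a free 7-OH). A hindered phenol nucleophile, competing intermolecular O-alkylation and a polar product that is hard to separate from Ph3PO are the concerns. The fallback sets out from 15 and comes back at 17. Mesylation (MsCl, Et3N, CH2Cl2, 0 °C) gives (2S)-3-[2,4-bis(benzyloxy)-3-methoxyphenyl]-2-(2,3,4,5-tetramethoxyphenyl)propyl methanesulfonate F4. Hydrogenolysis (H2, Pd/C, EtOAc) gives (2S)-3-(2,4-dihydroxy-3-methoxyphenyl)-2-(2,3,4,5-tetramethoxyphenyl)propyl methanesulfonate F5. K2CO3 in acetone at high dilution then closes the ring by intramolecular Williamson etherification to 17.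

**Further compounds**
F1 | step 5 | (2R)-5-[2,4-bis(benzyloxy)-3-methoxyphenyl]pent-3-yn-2-ol | C[C@@H](O)C#CCc1ccc(OCc2ccccc2)c(OC)c1OCc1ccccc1
F2 | step 5 | (2R,3E)-5-[2,4-bis(benzyloxy)-3-methoxyphenyl]pent-3-en-2-ol | C[C@@H](O)/C=C/Cc1ccc(OCc2ccccc2)c(OC)c1OCc1ccccc1
F3 | step 8 | (4S)-5-[2,4-bis(benzyloxy)-3-methoxyphenyl]-4-(2,3,4,5-tetramethoxyphenyl)pentane-2,3-diol | CC(O)C(O)[C@@H](Cc1ccc(OCc2ccccc2)c(OC)c1OCc1ccccc1)c1cc(OC)c(OC)c(OC)c1OC
F4 | step 10 | (2S)-3-[2,4-bis(benzyloxy)-3-methoxyphenyl]-2-(2,3,4,5-tetramethoxyphenyl)propyl methanesulfonate | CS(=O)(=O)OC[C@@H](Cc1ccc(OCc2ccccc2)c(OC)c1OCc1ccccc1)c1cc(OC)c(OC)c(OC)c1OC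
F5 | step 10 | (2S)-3-(2,4-dihydroxy-3-methoxyphenyl)-2-(2,3,4,5-tetramethoxyphenyl)propyl methanesulfonate | CS(=O)(=O)OC[C@@H](Cc1ccc(O)c(OC)c1O)c1cc(OC)c(OC)c(OC)c1OC
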